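## Structural features

Labdane locants are used: ring A is C1–C5/C10, ring B is C5–C10, the chain is C11–C15. The target is a trans-fused decalin with a gem-dimethyl group on C4, an angular methyl on C10, a trisubstituted C7=C8 alkene bearing a methyl on C8, and a five-carbon chain on C9. The chain ends in a 13,14,15-triol whose secondary (O14) and primary (O15) hydroxyls are acetylated while the tertiary 13-OH is free. Ring B holds three contiguous stereocentres (5R, 10R quaternary, 9R): H5 is trans to the C10 methyl and the C9 chain is cis to it. The chain holds two contiguous centres (13S, 14R) that are insulated from the ring by C11–C12, so the ring cannot control them. The fragile points are the allylic C9–H (acid moves the alkene to C8=C9), the tertiary 13-OH facing that alkene (acid closes an 8,13-ether) and the acetates (hydrolysis, O14 to O13 migration). The real difficulty is the quaternary C10 in the correct relation to C5, and a C9–H centre that must be created beside an alkene that stays at C7=C8. Ring B (C5 carrying C4, C6, C7=C8 with its methyl, C9, C10) has the carbon pattern of (S)-carvone with the isopropenyl carbon as C4; the key step exploits this by closing ring A through one C3–C4 bond from a C4 cation onto a Z-vinylsilane hung on C10.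

## Logic of the disconnections

25 to 24 to 23: the two acyl C–O bonds at O14 and O15 are cut first, then the O–C and O–Si bonds of the protecting groups. The esters are the most base-labile groups and must come last. This leaves a protected triol that tolerates organolithium and palladium chemistry. The forward steps must acetylate only the primary and secondary hydroxyls and must unmask the triol without protonating C7=C8.

23 to 22: the C9–H bond is exchanged for a C9–O bond (tertiary allylic carbonate) with the alkene left at C7=C8. This turns C9 into the carbon of a ketone adduct and postpones its configuration. The forward hydride transfer must go to C9 and not C7, on the face opposite the leaving group.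

22 to 9 and 19 (through 20 and 21): the C9–C11 bond, the only ring-to-chain bond, is cut. The molecule falls into a C14 bicyclic enone and a C6 chain that already carries both chain stereocentres, so the plan is convergent. The forward step needs 1,2-addition to a congested enone anti to the C10 methyl, by a nucleophile that tolerates its own oxygen functions.

9 to 8: unsaturation is reintroduced at C2–C3 as the footprint of a vinylsilane terminator. The forward hydrogenation must distinguish a disubstituted alkene from the conjugated trisubstituted one.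

8 to 7: the C3–C4 bond is cut and ring A opens. What remains is a monocycle that already holds C5 and C10 with trans arms. The forward step must protonate the isopropenyl group selectively and close the ring before the C4 cation loses a proton.

7 to 6 to 3 and 4 to 1: the Z-alkene is traced to an alkyne, then the C10–C1 and C10–CH3 bonds are cut. Methyl goes in first so that the larger propargyl electrophile enters anti to the isopropenyl group and fixes C10. The gain is a commercial terpene as the source of C5.

19 to 18 to 16 to 15 to 13 (through 17 and 14): the C11–I bond is traced to a C11 alcohol and then to a terminal alkene, the acetonide is removed, and the C11–C12 bond is cut at an epoxide CH2. The forward opening must occur at CH2 so that the C13–O bond and its configuration are untouched.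

13 to 12 to 10 and 11: the epoxide C–O bonds are cut in a kinetic resolution that sets C13 and C14 together, then the C13–C14 bond is cut to an aldehyde and a Grignard reagent. The forward step needs a useful rate difference between the enantiomers of 12 and erythro selectivity.

## Other disconnections considered

Alternative 1: The cut removes C5–C10 and C8–C9 together, so both rings open to one chain. In the forward step a Me2AlCl-chelated (E)-enoyl imide (C9=C10, C11 as the imide carbonyl) adds to a tethered 2-silyloxy diene (C5=C6–C7=C8) to give A1.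
- In favour: one concerted step would set C5, C10 and C9, and C9 would carry carbon from the start. On the C9 centre this alternative is the better plan, because the chosen route sets C9 late by hydride transfer. Its stereochemical model (chelated auxiliary, intramolecular transition state) is at least the equal of a cation–olefin closure in predictability.
- Against: the dienophile is β,β-disubstituted at C10 and the diene terminus C5 sits next to quaternary C4, both of which should slow the cycloaddition. The silyl enol ether may not tolerate the Lewis acid. The C7 oxygen must later be converted into the C7=C8 alkene, and the C8 centre is made only to be erased. C11 is at the acyl level, so C12–C15 must be joined at a neopentyl-type carbon after reduction.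
- Comparison: the open-chain triene needs several stereodefined alkenes, so the step count would be clearly higher than in the chosen plan, which buys ring B with its methyl, alkene and carbonyl in place.

Alternative 2: The cut is C9–C10. In the forward step SnCl4 chelates the β-keto ester of A3, a proton adds to C5 of the ring alkene and the enol carbon C9 bonds to C10, giving the trans-fused keto ester A2.
- In favour: ring A with its gem-dimethyl group and the C10 methyl comes ready-made from a bulk ketone. Here the alternative is better than the chosen plan, which has to build ring A. Acid-promoted closure of such keto esters is a long-established reaction type, so the key bond formation carries less mechanistic risk than the chosen key step.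
- Against: the absolute configuration would rest on a phenylmenthyl ester (the enantiomer that furnishes the drawn decalin of A2) discriminating the faces of a remote tetrasubstituted alkene, a much weaker lever than a purchased stereocentre. A2 has a C8 ketone where the target needs C8–CH3 and C7=C8, so methyl addition and a regioselective dehydration (three alkenes possible) would be needed. C9 is epimerisable, and the chain must again be attached at C11.
- Comparison: the route to the bicyclic core is the equal of or shorter than the chosen one. Enantiocontrol and the C7–C9 adjustments are weaker, and the overall count is comparable.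

Alternative 3: The cut is C5=C6. In the forward step a base-mediated intramolecular aldol condensation of diketone A5 closes ring B as enone A4.
- In favour: judged as a single step this is the most dependable ring formation of the four plans, and in that respect it is better than the chosen key step. C10 is quaternary before ring closure and cannot epimerise.
- Against: A5 needs an enantioselective Michael addition at a crowded α-carbon. A4 has oxygen at C7, unsaturation at C5=C6 and nothing at C8 or C9. H5 would need a dissolving-metal reduction, C8 a methylation, and C9 (β to the carbonyl, next to quaternary C10) a dehydrogenation and conjugate addition, before C7 is deoxygenated into the alkene.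
- Comparison: structural overlap with the target is the lowest and the step count the highest. Carvone already supplies the C8 methyl, C7=C8 and a C9 carbonyl.

Key step: step 4

Remark on the chemistry: short-lived carbocations and catalyst-bound species are described in the Why lines and carry no number; stoichiometric species that persist in the flask and react on are numbered.

## Route

Step 1
Reactants: 1 (S)-(+)-carvone
Product: 3 (5S)-2,6-dimethyl-5-(prop-1-en-2-yl)cyclohex-2-en-1-one (both C6 epimers), via lithium dienolate 2 (not isolated)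
Conditions: LiN(iPr)2, THF, −78 °C; CH3I, −78 → 0 °C
Reagents that add atoms: iodomethane, CI
Why: Kinetic deprotonation at the α′-methylene gives the cross-conjugated dienolate, and SN2 methylation (enolate alkylation) installs the future C10 methyl; the epimer ratio at C6 is irrelevant because that carbon is planarised again in step 2.

Step 2
Reactants: 3 (5S)-2,6-dimethyl-5-(prop-1-en-2-yl)cyclohex-2-en-1-one; 4 3-bromo-1-(trimethylsilyl)prop-1-yne
Product: 6 (5R,6R)-2,6-dimethyl-5-(prop-1-en-2-yl)-6-[3-(trimethylsilyl)prop-2-yn-1-yl]cyclohex-2-en-1-one, via lithium enolate 5 (not isolated)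
Conditions: LiN(iPr)2, THF, −78 °C; 4, DMPU, −78 → 0 °C
Reagents that add atoms: none
Why: Enolate alkylation at the methyl-bearing α′-carbon creates the quaternary centre (future C10); the propargylic bromide approaches the enolate face anti to the adjacent isopropenyl group, so the new chain is trans to it and the methyl cis, which is the arrangement a trans ring fusion needs.

Step 3
Reactants: 6 (5R,6R)-2,6-dimethyl-5-(prop-1-en-2-yl)-6-[3-(trimethylsilyl)prop-2-yn-1-yl]cyclohex-2-en-1-one
Product: 7 (5R,6R)-2,6-dimethyl-5-(prop-1-en-2-yl)-6-[(2Z)-3-(trimethylsilyl)prop-2-en-1-yl]cyclohex-2-en-1-one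
Conditions: H2 (1 atm), Pd/CaCO3 poisoned with Pb(OAc)2, quinoline, EtOAc, rt
Reagents that add atoms: none
Why: Syn semihydrogenation of the silylalkyne on the poisoned catalyst gives the Z-vinylsilane; the alkyne binds far more strongly than the 1,1-disubstituted and conjugated alkenes, which should survive if uptake is stopped at one equivalent.

Step 4
Reactants: 7 (5R,6R)-2,6-dimethyl-5-(prop-1-en-2-yl)-6-[(2Z)-3-(trimethylsilyl)prop-2-en-1-yl]cyclohex-2-en-1-one
Product: 8 (4aR,8aR)-2,5,5,8a-tetramethyl-4a,5,8,8a-tetrahydronaphthalen-1(4H)-one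
Conditions: CF3SO3H (2 equiv), CH2Cl2, −78 → −40 °C; NaHCO3 (aq.)
Reagents that add atoms: none
Why: Triflic acid protonates the terminal carbon of the isopropenyl alkene to give the tertiary C4 cation, while the enone is only O-protonated and its C7=C8 bond thereby deactivated. The silicon-bearing carbon C3 of the Z-vinylsilane attacks C4, the resulting C2 cation is stabilised by hyperconjugation with the C3–Si bond, and triflate removes silicon to leave the C2=C3 alkene; this is a vinylsilane-terminated cation–olefin cyclisation of the kind used to terminate polyene cyclisations. Ring A closes in a 6-endo-trig mode with respect to the vinylsilane, since closure through C2 to a five-membered ring would put the charge on a carbon α to silicon. No stereocentre is created: C5 and C10 are already fixed, and because the two arms are trans (diequatorial) on ring B the only unstrained closure is the trans-fused one. Replacement of silicon with retention requires the Z geometry, because only then do C1 and C4 end up cis on the new ring alkene. The step needs protonation of the isopropenyl group in preference to the vinylsilane, which the more stable tertiary cation and the low temperature should secure, and ring closure faster than proton loss from C4 towards C5, which the six-membered intramolecular transition state and the non-basic counter-ion should secure.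

Step 5
Reactants: 8 (4aR,8aR)-2,5,5,8a-tetramethyl-4a,5,8,8a-tetrahydronaphthalen-1(4H)-one
Product: 9 (4aR,8aR)-2,5,5,8a-tetramethyl-4a,5,6,7,8,8a-hexahydronaphthalen-1(4H)-one
Conditions: RhCl(PPh3)3 (5 mol %), H2 (1–3 atm), toluene/EtOH, rt
Reagents that add atoms: none
Why: Homogeneous hydrogenation with RhCl(PPh3)3 reduces the cis-disubstituted C2=C3 alkene and leaves the trisubstituted, conjugated C7=C8 bond alone, the same selectivity that allows the isopropenyl group of carvone to be reduced beside its enone.

Step 6
Reactants: 10 (tert-butyldimethylsilyloxy)acetaldehyde; 11 isopropenylmagnesium bromide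
Product: 12 rac-1-[(tert-butyldimethylsilyl)oxy]-3-methylbut-3-en-2-ol
Conditions: THF, −78 → 0 °C; then H2O
Reagents that add atoms: none
Why: Grignard addition to the aldehyde forms the C13–C14 bond and gives the racemic 2-substituted allylic alcohol needed for resolution.

Step 7
Reactants: 12 rac-1-[(tert-butyldimethylsilyl)oxy]-3-methylbut-3-en-2-ol
Product: 13 (1R)-2-[(tert-butyldimethylsilyl)oxy]-1-[(2S)-2-methyloxiran-2-yl]ethan-1-ol
Conditions: Ti(OiPr)4 (0.2 equiv), D-(−)-diisopropyl tartrate (0.25 equiv), t-BuOOH (0.5 equiv), 4 Å molecular sieves, CH2Cl2, −20 °C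
Reagents that add atoms: tert-butyl hydroperoxide, CC(C)(C)OO
Why: Sharpless kinetic resolution: with the D-(−)-tartrate the (S)-enantiomer of 12 should be epoxidised faster, on the face that gives the erythro epoxy alcohol, which sets C13 (S) and C14 (R) in one event. The reaction is stopped below half conversion and the unreacted (R)-alcohol is removed by chromatography.

Step 8
Reactants: 13 (1R)-2-[(tert-butyldimethylsilyl)oxy]-1-[(2S)-2-methyloxiran-2-yl]ethan-1-ol
Product: 15 (2R,3S)-1-[(tert-butyldimethylsilyl)oxy]-3-methylhex-5-ene-2,3-diol, via bromomagnesium alkoxide 14 (not isolated)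
Conditions: CH2=CHMgBr (3 equiv), CuBr·SMe2 (10 mol %), THF, −40 → 0 °C; then H2O
Reagents that add atoms: vinylmagnesium bromide, C=C[Mg]Br
Why: Copper-catalysed SN2 opening of the 2,2-disubstituted epoxide at its CH2 terminus (C12); the C13–O bond is not touched, so C13 keeps its configuration, and the first equivalent of Grignard reagent only deprotonates the hydroxyl.

Step 9
Reactants: 15 (2R,3S)-1-[(tert-butyldimethylsilyl)oxy]-3-methylhex-5-ene-2,3-diol
Product: 16 tert-butyldimethyl{[(4R,5S)-2,2,5-trimethyl-5-(prop-2-en-1-yl)-1,3-dioxolan-4-yl]methoxy}silane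
Conditions: (CH3)2C(OCH3)2, pyridinium p-toluenesulfonate (cat.), CH2Cl2, rt
Reagents that add atoms: 2,2-dimethoxypropane, COC(C)(C)OC
Why: Transketalisation on the only 1,2-diol ties O13 and O14 into an acetonide, which removes every acidic proton before the organolithium step and cannot undergo silyl migration to carbon.

Step 10
Reactants: 16 tert-butyldimethyl{[(4R,5S)-2,2,5-trimethyl-5-(prop-2-en-1-yl)-1,3-dioxolan-4-yl]methoxy}silane
Product: 18 2-[(4S,5R)-5-{[(tert-butyldimethylsilyl)oxy]methyl}-2,2,4-trimethyl-1,3-dioxolan-4-yl]ethan-1-ol, via aldehyde 17 (not isolated)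
Conditions: O3, CH2Cl2/MeOH, −78 °C; NaBH4, −78 °C → rt
Reagents that add atoms: ozone, [O-][O+]=O
Why: Ozonolysis removes the terminal carbon of the alkene and leaves C11 as an aldehyde, which NaBH4 reduces in the same flask to the primary alcohol; no stereocentre is involved.

Step 11
Reactants: 18 2-[(4S,5R)-5-{[(tert-butyldimethylsilyl)oxy]methyl}-2,2,4-trimethyl-1,3-dioxolan-4-yl]ethan-1-ol
Product: 19 tert-butyl{[(4R,5S)-5-(2-iodoethyl)-2,2,5-trimethyl-1,3-dioxolan-4-yl]methoxy}dimethylsilane
Conditions: I2, PPh3, imidazole, CH2Cl2, 0 °C → rt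
Reagents that add atoms: iodine, II
Why: Appel-type iodination of the primary alcohol through its alkoxyphosphonium salt; the buffered conditions leave the acetonide and silyl ether intact.

Step 12
Reactants: 19 tert-butyl{[(4R,5S)-5-(2-iodoethyl)-2,2,5-trimethyl-1,3-dioxolan-4-yl]methoxy}dimethylsilane; 9 (4aR,8aR)-2,5,5,8a-tetramethyl-4a,5,6,7,8,8a-hexahydronaphthalen-1(4H)-one
Product: 22 methyl (1R,4aR,8aR)-1-{2-[(4S,5R)-5-{[(tert-butyldimethylsilyl)oxy]methyl}-2,2,4-trimethyl-1,3-dioxolan-4-yl]ethyl}-2,5,5,8a-tetramethyl-1,4,4a,5,6,7,8,8a-octahydronaphthalen-1-yl carbonate, via alkyllithium 20 (not isolated), via lithium alkoxide 21 (not isolated)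
Conditions: t-BuLi (2 equiv per 19), Et2O/pentane, −78 °C; 9, −78 → −30 °C; ClCO2CH3, −78 °C → rt
Reagents that add atoms: methyl chloroformate, COC(=O)Cl
Why: Iodine–lithium exchange gives a primary alkyllithium whose oxygen is γ and therefore cannot eliminate; it should add 1,2 to the enone by axial attack on the β-face, anti to the axial C10 methyl, so C11 is β and the alkoxide α. Trapping the lithium alkoxide in the flask with methyl chloroformate avoids a separate acylation of a hindered tertiary alcohol.

Step 13
Reactants: 22 methyl (1R,4aR,8aR)-1-{2-[(4S,5R)-5-{[(tert-butyldimethylsilyl)oxy]methyl}-2,2,4-trimethyl-1,3-dioxolan-4-yl]ethyl}-2,5,5,8a-tetramethyl-1,4,4a,5,6,7,8,8a-octahydronaphthalen-1-yl carbonate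
Product: 23 tert-butyldimethyl{[(4R,5S)-2,2,5-trimethyl-5-{2-[(1R,4aR,8aR)-2,5,5,8a-tetramethyl-1,4,4a,5,6,7,8,8a-octahydronaphthalen-1-yl]ethyl}-1,3-dioxolan-4-yl]methoxy}silane
Conditions: Pd(OAc)2/PBu3 (1:1, 5 mol %), HCO2H, Et3N, THF, 40 °C
Reagents that add atoms: none
Why: Palladium-catalysed formate hydrogenolysis of an allylic carbonate (Tsuji type): zerovalent palladium ionises the carbonate from the β-face, opposite the leaving group, formate takes the place of methyl carbonate on the metal, and loss of CO2 transfers hydride to the more substituted allyl terminus C9 on the palladium-bearing face. H9 therefore ends up β, the chain α (cis to the C10 methyl), and the alkene stays at C7=C8; PBu3 is the ligand that favours delivery to the more substituted terminus.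

Step 14
Reactants: 23 tert-butyldimethyl{[(4R,5S)-2,2,5-trimethyl-5-{2-[(1R,4aR,8aR)-2,5,5,8a-tetramethyl-1,4,4a,5,6,7,8,8a-octahydronaphthalen-1-yl]ethyl}-1,3-dioxolan-4-yl]methoxy}silane
Product: 24 (2R,3S)-3-methyl-5-[(1R,4aR,8aR)-2,5,5,8a-tetramethyl-1,4,4a,5,6,7,8,8a-octahydronaphthalen-1-yl]pentane-1,2,3-triol
Conditions: p-TsOH·H2O (10 mol %), MeOH, 0 °C → rt; Et3N
Reagents that add atoms: none
Why: Acid-catalysed methanolysis removes the acetonide (transketalisation) and the primary silyl ether in one operation; a catalytic sulfonic acid at or below room temperature should be too weak to protonate C7=C8, which would otherwise be trapped by O13 as an 8,13-ether.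

Step 15
Reactants: 24 (2R,3S)-3-methyl-5-[(1R,4aR,8aR)-2,5,5,8a-tetramethyl-1,4,4a,5,6,7,8,8a-octahydronaphthalen-1-yl]pentane-1,2,3-triol
Product: 25 (2R,3S)-3-hydroxy-3-methyl-5-[(1R,4aR,8aR)-2,5,5,8a-tetramethyl-1,4,4a,5,6,7,8,8a-octahydronaphthalen-1-yl]pentane-1,2-diyl diacetate
Conditions: Ac2O (2.5 equiv), pyridine, DMAP (2 mol %), CH2Cl2, 0 °C → rt
Reagents that add atoms: acetic anhydride, CC(=O)OC(C)=O
Why: Chemoselective O-acetylation: the primary and secondary hydroxyls react while the tertiary 13-OH should not under these conditions, and the short, mildly basic treatment gives no opportunity for acyl migration.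

## Compound list

1 | (S)-(+)-carvone, (5S)-2-methyl-5-(prop-1-en-2-yl)cyclohex-2-en-1-one | CC1=CC[C@@H](CC1=O)C(C)=C | starting material
2 | lithium dienolate of 1 (O–C1=C6 and C2=C3; isopropenyl-bearing carbon unchanged) | [Li]OC1=C[C@@H](C(C)=C)CC=C1C | intermediate
3 | (5S)-2,6-dimethyl-5-(prop-1-en-2-yl)cyclohex-2-en-1-one (6-methylcarvone, both C6 epimers) | O=C1C(C)=CC[C@H](C(C)=C)C1C | intermediate
4 | 3-bromo-1-(trimethylsilyl)prop-1-yne | C[Si](C)(C)C#CCBr | starting material
5 | lithium enolate of 3 (O–C1=C6(CH3) and C2=C3) | [Li]OC1=C(C)[C@@H](C(C)=C)CC=C1C | intermediate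
6 | (5R,6R)-2,6-dimethyl-5-(prop-1-en-2-yl)-6-[3-(trimethylsilyl)prop-2-yn-1-yl]cyclohex-2-en-1-one (same spatial arrangement at C5 as in 3; the descriptor changes because C6 is now quaternary) | O=C1C(C)=CC[C@H](C(C)=C)[C@@]1(C)CC#C[Si](C)(C)C | intermediate
7 | (5R,6R)-2,6-dimethyl-5-(prop-1-en-2-yl)-6-[(2Z)-3-(trimethylsilyl)prop-2-en-1-yl]cyclohex-2-en-1-one | O=C1C(C)=CC[C@H](C(C)=C)[C@@]1(C)C/C=C\[Si](C)(C)C | intermediate
8 | (4aR,8aR)-2,5,5,8a-tetramethyl-4a,5,8,8a-tetrahydronaphthalen-1(4H)-one (trans-fused; C2=C3 and C7=C8 in labdane locants) | O=C1C(C)=CC[C@@H]2C(C)(C)C=CC[C@@]12C | intermediate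
9 | (4aR,8aR)-2,5,5,8a-tetramethyl-4a,5,6,7,8,8a-hexahydronaphthalen-1(4H)-one | O=C1C(C)=CC[C@@H]2C(C)(C)CCC[C@@]12C | intermediate
10 | (tert-butyldimethylsilyloxy)acetaldehyde | CC(C)(C)[Si](C)(C)OCC=O | starting material
11 | isopropenylmagnesium bromide | CC(=C)[Mg]Br | starting material
12 | rac-1-[(tert-butyldimethylsilyl)oxy]-3-methylbut-3-en-2-ol | CC(C)(C)[Si](C)(C)OCC(O)C(C)=C | intermediate
13 | (1R)-2-[(tert-butyldimethylsilyl)oxy]-1-[(2S)-2-methyloxiran-2-yl]ethan-1-ol (erythro) | CC(C)(C)[Si](C)(C)OC[C@@H](O)[C@@]1(C)OC1 | intermediate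
14 | bromomagnesium alkoxide of 13 | CC(C)(C)[Si](C)(C)OC[C@@H](O[Mg]Br)[C@@]1(C)OC1 | intermediate
15 | (2R,3S)-1-[(tert-butyldimethylsilyl)oxy]-3-methylhex-5-ene-2,3-diol | C=CC[C@](C)(O)[C@H](O)CO[Si](C)(C)C(C)(C)C | intermediate
16 | tert-butyldimethyl{[(4R,5S)-2,2,5-trimethyl-5-(prop-2-en-1-yl)-1,3-dioxolan-4-yl]methoxy}silane | C=CC[C@]1(C)OC(C)(C)O[C@@H]1CO[Si](C)(C)C(C)(C)C | intermediate
17 | 2-[(4S,5R)-5-{[(tert-butyldimethylsilyl)oxy]methyl}-2,2,4-trimethyl-1,3-dioxolan-4-yl]acetaldehyde | O=CC[C@]1(C)OC(C)(C)O[C@@H]1CO[Si](C)(C)C(C)(C)C | intermediate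
18 | 2-[(4S,5R)-5-{[(tert-butyldimethylsilyl)oxy]methyl}-2,2,4-trimethyl-1,3-dioxolan-4-yl]ethan-1-ol | OCC[C@]1(C)OC(C)(C)O[C@@H]1CO[Si](C)(C)C(C)(C)C | intermediate
19 | tert-butyl{[(4R,5S)-5-(2-iodoethyl)-2,2,5-trimethyl-1,3-dioxolan-4-yl]methoxy}dimethylsilane | ICC[C@]1(C)OC(C)(C)O[C@@H]1CO[Si](C)(C)C(C)(C)C | intermediate
20 | primary alkyllithium from 19 (lithium in place of iodine) | [Li]CC[C@]1(C)OC(C)(C)O[C@@H]1CO[Si](C)(C)C(C)(C)C | intermediate
21 | lithium (1R,4aR,8aR)-1-{2-[(4S,5R)-5-{[(tert-butyldimethylsilyl)oxy]methyl}-2,2,4-trimethyl-1,3-dioxolan-4-yl]ethyl}-2,5,5,8a-tetramethyl-1,4,4a,5,6,7,8,8a-octahydronaphthalen-1-olate (chain β, oxygen α at C9) | [Li]O[C@]1(CC[C@]3(C)OC(C)(C)O[C@@H]3CO[Si](C)(C)C(C)(C)C)C(C)=CC[C@@H]2C(C)(C)CCC[C@@]12C | intermediate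
22 | methyl carbonate of the tertiary allylic alcohol corresponding to 21 | COC(=O)O[C@]1(CC[C@]3(C)OC(C)(C)O[C@@H]3CO[Si](C)(C)C(C)(C)C)C(C)=CC[C@@H]2C(C)(C)CCC[C@@]12C | intermediate
23 | tert-butyldimethyl{[(4R,5S)-2,2,5-trimethyl-5-{2-[(1R,4aR,8aR)-2,5,5,8a-tetramethyl-1,4,4a,5,6,7,8,8a-octahydronaphthalen-1-yl]ethyl}-1,3-dioxolan-4-yl]methoxy}silane | CC(C)(C)[Si](C)(C)OC[C@H]3OC(C)(C)O[C@@]3(C)CC[C@@H]1C(C)=CC[C@@H]2C(C)(C)CCC[C@@]12C | intermediate
24 | (2R,3S)-3-methyl-5-[(1R,4aR,8aR)-2,5,5,8a-tetramethyl-1,4,4a,5,6,7,8,8a-octahydronaphthalen-1-yl]pentane-1,2,3-triol | OC[C@@H](O)[C@@](C)(O)CC[C@@H]1C(C)=CC[C@@H]2C(C)(C)CCC[C@@]12C | intermediate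
25 | (2R,3S)-3-hydroxy-3-methyl-5-[(1R,4aR,8aR)-2,5,5,8a-tetramethyl-1,4,4a,5,6,7,8,8a-octahydronaphthalen-1-yl]pentane-1,2-diyl diacetate (labdane locants 5R,9R,10R,13S,14R) | CC(=O)OC[C@@H](OC(C)=O)[C@@](C)(O)CC[C@@H]1C(C)=CC[C@@H]2C(C)(C)CCC[C@@]12C | target

## Step count and least certain steps

Total: 15 steps. Longest linear sequence: 10 steps (steps 6–15, from 10 and 11); the carvone branch contributes 9 (steps 1–5 and 12–15).

Step 4 (key step). The most likely failure is proton loss from the C4 cation towards C5, which would erode the C5 configuration on re-protonation or drain material into a conjugated dienone. Protodesilylation of the vinylsilane by triflic acid before ring closure is the second risk. The fallback avoids free protons and sets out from 6. Gaseous HCl in CH2Cl2 at −20 °C should add to the isopropenyl group to give the tertiary chloride (5S,6R)-5-(2-chloropropan-2-yl)-2,6-dimethyl-6-[3-(trimethylsilyl)prop-2-yn-1-yl]cyclohex-2-en-1-one F1. Semihydrogenation as in step 3 would give the Z-vinylsilane chloride F2. SnCl4 in CH2Cl2 at −78 °C would then ionise the C–Cl bond under aprotic conditions, with chloride removing silicon after ring closure. The fallback returns to the route at 8.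

Step 13. The π-allylpalladium intermediate may undergo β-hydride elimination to dienes, hydride may go to C7 and give the tetrasubstituted C8=C9 isomer, or any facial leakage in step 12 would be carried into C9. The fallback sets C9 by dissolving-metal reduction instead and sets out from 21. Quenching 21 with water instead of methyl chloroformate would give the tertiary allylic alcohol F3. Pyridinium chlorochromate, [C5H5NH][CrO3Cl], in CH2Cl2 should effect the oxidative 1,3-transposition to the 7-oxo-8(9)-ene F4. Li in NH3/THF with one equivalent of t-BuOH at −78 °C, removal of NH3 and addition of PhNTf2 would give the enol triflate F5; axial protonation at C9 places H9 on the β-face whatever the configuration of F3. Pd(OAc)2, PPh3, HCO2H and Bu3N in DMF at 60 °C would replace the triflate by hydrogen. The fallback returns at 23.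

Step 12. The carbonyl lies between quaternary C10 and the C8 methyl, so addition may be slow enough for γ-deprotonation at C6 to return 9, and acylation of the crowded alkoxide in the flask may stall. The fallback forms C9–C11 by cross-coupling and sets out from 9 and 19. LiN(iPr)2 and PhNTf2 would convert 9 into the dienyl triflate (4aR,8aR)-2,5,5,8a-tetramethyl-4a,5,6,7,8,8a-hexahydronaphthalen-1-yl trifluoromethanesulfonate F6. Activated zinc dust in THF/DMA would convert 19 into the alkylzinc iodide F7. Negishi coupling with PdCl2(dppf) would give the homoannular diene F8. 1,4-Hydrogenation of this s-cis diene with (η6-naphthalene)Cr(CO)3 and H2 (30 atm) in THF at 45 °C should add hydrogen to C6 and C9 from the face opposite the C10 methyl and leave C7=C8. The fallback returns at 23.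

Step 3. The silylalkyne may take up hydrogen slowly on the poisoned catalyst, and the isopropenyl group may then be reduced as well. The fallback makes the Z-vinylsilane on a small molecule with no other alkene, and sets out from 3 through its enolate 5. Purchased 3-(trimethylsilyl)prop-2-yn-1-ol would be semihydrogenated (H2, Ni(OAc)2/NaBH4, ethylenediamine, EtOH) to (2Z)-3-(trimethylsilyl)prop-2-en-1-ol F9 and brominated (CBr4, PPh3) to [(1Z)-3-bromoprop-1-en-1-yl]trimethylsilane F10. Alkylation of 5 with F10 under the conditions of step 2 gives the precursor directly. The fallback returns at 7.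

Step 7. The silyloxymethyl group may reduce the rate difference between the enantiomers, giving 13 of insufficient enantiomeric purity, and the resolution cannot pass half of the material. The fallback separates the two tasks and sets out from 12. Burkholderia cepacia lipase with vinyl acetate should acylate the (R)-alcohol to the acetate F12 and leave (2S)-1-[(tert-butyldimethylsilyl)oxy]-3-methylbut-3-en-2-ol F11; this assignment follows the empirical size rule and would have to be confirmed, and if it were reversed the acetate fraction would be hydrolysed and used. Hydroxyl-directed epoxidation of F11 with VO(acac)2 and t-BuOOH, which favours the erythro isomer for 2-substituted allylic alcohols, returns to the route at 13.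

## Further compounds

F1 | step 4 | (5S,6R)-5-(2-chloropropan-2-yl)-2,6-dimethyl-6-[3-(trimethylsilyl)prop-2-yn-1-yl]cyclohex-2-en-1-one | O=C1C(C)=CC[C@H](C(C)(C)Cl)[C@@]1(C)CC#C[Si](C)(C)C
F2 | step 4 | (5S,6R)-5-(2-chloropropan-2-yl)-2,6-dimethyl-6-[(2Z)-3-(trimethylsilyl)prop-2-en-1-yl]cyclohex-2-en-1-one | O=C1C(C)=CC[C@H](C(C)(C)Cl)[C@@]1(C)C/C=C\[Si](C)(C)C
F3 | step 13 | (1R,4aR,8aR)-1-{2-[(4S,5R)-5-{[(tert-butyldimethylsilyl)oxy]methyl}-2,2,4-trimethyl-1,3-dioxolan-4-yl]ethyl}-2,5,5,8a-tetramethyl-1,4,4a,5,6,7,8,8a-octahydronaphthalen-1-ol | O[C@]1(CC[C@]3(C)OC(C)(C)O[C@@H]3CO[Si](C)(C)C(C)(C)C)C(C)=CC[C@@H]2C(C)(C)CCC[C@@]12C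
F4 | step 13 | (4aR,8aR)-4-{2-[(4S,5R)-5-{[(tert-butyldimethylsilyl)oxy]methyl}-2,2,4-trimethyl-1,3-dioxolan-4-yl]ethyl}-3,4a,8,8-tetramethyl-4a,5,6,7,8,8a-hexahydronaphthalen-2(1H)-one | O=C1C[C@@H]2C(C)(C)CCC[C@@]2(C)C(CC[C@]3(C)OC(C)(C)O[C@@H]3CO[Si](C)(C)C(C)(C)C)=C1C
F5 | step 13 | enol triflate of the saturated C7 ketone (labdane locants: 7-trifluoromethanesulfonyloxy-7-ene, 9β-H, protected chain as in 23) | CC1=C(OS(=O)(=O)C(F)(F)F)C[C@@H]2C(C)(C)CCC[C@@]2(C)[C@@H]1CC[C@]3(C)OC(C)(C)O[C@@H]3CO[Si](C)(C)C(C)(C)C
F6 | step 12 | (4aR,8aR)-2,5,5,8a-tetramethyl-4a,5,6,7,8,8a-hexahydronaphthalen-1-yl trifluoromethanesulfonate | O=S(=O)(OC1=C(C)C=C[C@@H]2C(C)(C)CCC[C@@]12C)C(F)(F)F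
F7 | step 12 | {2-[(4S,5R)-5-{[(tert-butyldimethylsilyl)oxy]methyl}-2,2,4-trimethyl-1,3-dioxolan-4-yl]ethyl}zinc iodide | I[Zn]CC[C@]1(C)OC(C)(C)O[C@@H]1CO[Si](C)(C)C(C)(C)C
F8 | step 12 | tert-butyldimethyl{[(4R,5S)-2,2,5-trimethyl-5-{2-[(4aR,8aR)-2,5,5,8a-tetramethyl-4a,5,6,7,8,8a-hexahydronaphthalen-1-yl]ethyl}-1,3-dioxolan-4-yl]methoxy}silane | C1(CC[C@]3(C)OC(C)(C)O[C@@H]3CO[Si](C)(C)C(C)(C)C)=C(C)C=C[C@@H]2C(C)(C)CCC[C@@]12C
F9 | step 3 | (2Z)-3-(trimethylsilyl)prop-2-en-1-ol | C[Si](C)(C)/C=C\CO
F10 | step 3 | [(1Z)-3-bromoprop-1-en-1-yl]trimethylsilane | C[Si](C)(C)/C=C\CBr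
F11 | step 7 | (2S)-1-[(tert-butyldimethylsilyl)oxy]-3-methylbut-3-en-2-ol | CC(C)(C)[Si](C)(C)OC[C@@H](O)C(C)=C
F12 | step 7 | (2R)-1-[(tert-butyldimethylsilyl)oxy]-3-methylbut-3-en-2-yl acetate | CC(C)(C)[Si](C)(C)OC[C@H](OC(C)=O)C(C)=C
A1 | alternative 1 | trans-fused bicyclic N-acyl (4R)-4-benzyloxazolidin-2-one with a C6=C7 tert-butyldimethylsilyl enol ether | O=C(N3[C@H](Cc4ccccc4)COC3=O)[C@@H]1[C@H](C)C(O[Si](C)(C)C(C)(C)C)=C[C@@H]2C(C)(C)CCC[C@@]12C
A2 | alternative 2 | 8-phenylmenthyl ester of the trans-fused bicyclic β-keto acid (C8 ketone, C9 ester; phenylmenthyl stereocentres left unspecified in the SMILES of A2 and A3) | O=C(OC3CC(C)CCC3C(C)(C)c3ccccc3)[C@@H]1C(=O)CC[C@@H]2C(C)(C)CCC[C@@]12C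
A3 | alternative 2 | 8-phenylmenthyl 3-oxo-5-(2,6,6-trimethylcyclohex-1-en-1-yl)pentanoate | O=C(CC(=O)CCC1=C(C)CCCC1(C)C)OC2CC(C)CCC2C(C)(C)c3ccccc3
A4 | alternative 3 | (S)-4a,8,8-trimethyl-4,4a,5,6,7,8-hexahydronaphthalen-2(3H)-one | O=C1CC[C@]2(C)CCCC(C)(C)C2=C1
A5 | alternative 3 | (S)-2,2,6-trimethyl-6-(3-oxobutyl)cyclohexan-1-one | CC(=O)CC[C@]1(C)CCCC(C)(C)C1=O
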